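**Retrosynthetic overview**
1. 12 <= 11 (loss of two benzyl groups) <= aryl lactone 7 + 2,2,4,4-tetramethylcyclobutane-1,3-dione 8. The enol-trione ring is cut at its C(=O)–CMe2 bond and at its C=C(OH) bond, and both bonds are made in one operation.
2. Enabling feature: the phenolic O on the aromatic carbon between the C-methyl carbon and the benzylic carbon can reach the trione-ring C=O next to the side-chain-bearing ring carbon (O–C(ar)–C(ar)–CH–C–C=O). The two are therefore tied up as a six-membered aryl lactone (chroman-2-one), and the remaining arc C(OH)–CMe2–C(=O)–CMe2 is the opened four-membered ring of 8.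
3. Both rings are temporary. Enolate addition to 8, strain-driven retro-aldol opening of the four-membered ring and Dieckmann closure onto the lactone carbonyl trade them for the six-membered carbocycle and the free phenol.
4. 7 <= 5 (O-benzylation) <= acylphloroglucinol 3 + (E)-4-methylpent-2-enal 4 by an enantioselective carbene-catalysed [3+3] annulation that sets the only stereocentre; 3 <= 1 + 2 (Friedel–Crafts acylation).
5. Ring order: arene (bought), lactone ring (step 2, temporary), trione carbocycle (step 4, with loss of the lactone and cyclobutane rings).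

Key step: step 4

Assumption 1: the enol-trione ring is written as the tautomer given; its enol forms interconvert freely and count as one compound.
Assumption 2: the sense of induction in step 2 is assigned by analogy with annulations of other stable enols; both antipodes of the triazolium salt are commercial, and the one that directs attack to the Re face of the enal beta-carbon is meant.
Assumption 3: lactone closure in step 2 is taken to occur through the OH para to the ketone; the isomeric lactone closed through the other ortho OH would pass through steps 3 to 5 to the same target, because step 4 erases the lactone.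

**Step 1**
Reactants: 1 2-methylphloroglucinol; 2 isobutyryl chloride
Product: 3 1-(2,4,6-trihydroxy-3-methylphenyl)-2-methylpropan-1-one
Conditions: AlCl3 (3.5 equiv), CH2Cl2/PhNO2, 0 to 45 °C; then ice/aq HCl
Reagents that add atoms: isobutyryl chloride, CC(C)C(=O)Cl
Why: Friedel–Crafts C-acylation of an electron-rich phloroglucinol, in which the two free ring positions of 1 are equivalent and the first acyl group deactivates the ring against a second acylation; no stereocentre is involved.

**Step 2**
Reactants: 3 1-(2,4,6-trihydroxy-3-methylphenyl)-2-methylpropan-1-one; 4 (E)-4-methylpent-2-enal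
Product: 5 (4S)-5,7-dihydroxy-8-methyl-6-(2-methylpropanoyl)-4-(propan-2-yl)chroman-2-one
Conditions: cis-1-amino-2-indanol-derived N-mesityl triazolium chloride (10 mol %), i-Pr2NEt (20 mol %), 3,3',5,5'-tetra-tert-butyldiphenoquinone (1.1 equiv), 4 Å MS, THF, rt
Reagents that add atoms: (E)-4-methylpent-2-enal, CC(C)/C=C/C=O
Why: Oxidative N-heterocyclic-carbene catalysis activates the enal as a catalyst-bound alpha,beta-unsaturated acyl azolium that takes up stable enols in a Coates–Claisen-type [3+3] annulation (formal Michael addition and lactonisation); 3 should react at its only unsubstituted ring carbon, the non-chelated and most acidic OH para to the ketone should close the lactone, and the indane wall of the chiral carbene shields one face of the acyl azolium so that the arene is delivered to the Re face of the beta-carbon, which sets the (S) centre.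

**Step 3**
Reactants: 5 (4S)-5,7-dihydroxy-8-methyl-6-(2-methylpropanoyl)-4-(propan-2-yl)chroman-2-one; 6 benzyl bromide
Product: 7 (4S)-5,7-bis(benzyloxy)-8-methyl-6-(2-methylpropanoyl)-4-(propan-2-yl)chroman-2-one
Conditions: BnBr (2.6 equiv), K2CO3 (3 equiv), n-Bu4NI (cat.), dry DMF, rt to 45 °C
Reagents that add atoms: benzyl bromide, BrCc1ccccc1
Why: Williamson ether synthesis on the two acidic phenols that flank the ketone, run under anhydrous carbonate conditions that should leave the aryl lactone closed and cannot touch the non-acidic C4 stereocentre.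

**Step 4**
Reactants: 7 (4S)-5,7-bis(benzyloxy)-8-methyl-6-(2-methylpropanoyl)-4-(propan-2-yl)chroman-2-one; 8 2,2,4,4-tetramethylcyclobutane-1,3-dione
Product: 11 2-{(1S)-1-[2,4-bis(benzyloxy)-6-hydroxy-5-methyl-3-(2-methylpropanoyl)phenyl]-2-methylpropyl}-3-hydroxy-4,4,6,6-tetramethylcyclohex-2-ene-1,5-dione, via cyclobutanol aldolate 9 (not isolated), via ring-opened keto lactone 10 (not isolated)
Conditions: 7 added to LiN(SiMe3)2 (3.5 equiv), THF, −78 °C; 8 (1.3 equiv), −78 °C to rt, then 50 °C; cold 1 M HCl
Reagents that add atoms: 2,2,4,4-tetramethylcyclobutane-1,3-dione, CC1(C)C(=O)C(C)(C)C1=O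
Why: Proposed new method: the lithium enolate of aryl lactone 7 adds through C3, anti to the pseudoaxial isopropyl group, to one of the two equivalent strained carbonyl groups of 8, and the 3-oxidocyclobutanone 9 so formed cleaves a ring C–C bond by strain-releasing retro-aldol fragmentation, which leaves the new C3–C(=O) bond in place and frees a tetrasubstituted isopropyl ketone enolate (the enolate form of 10). This enolate carbon attacks the lactone carbonyl in a Dieckmann-type 6-(enolendo)-exo-trig closure, either directly or, after proton exchange with the acidic C3–H and renewed deprotonation by the excess amide, through the acylketene that E1cB loss of the tethered phenoxide gives (then 6-(enolendo)-exo-dig), so that the one new ring, the tetramethylated trione carbocycle, closes while the lactone ring opens to the free phenol. The closest known reaction types are the opening of 8 by alkoxides, amines and organometallic reagents to 2,2,4-trimethyl-3-oxopentanoyl derivatives, the retro-aldol half of the De Mayo reaction and the Dieckmann condensation of preformed enolates to syncarpic-acid-type triones; their merger into a net insertion of the two-carbon CH2–C(=O) unit of an ester into a C–C bond of a cyclobutanedione is what is new. No stereocentre of 11 is made here: the C3 centre of 9 is transient and ends sp2, and the benzylic centre of 7, which is not acidic, is carried through and is shielded from retro-Michael scrambling because 11 rests as its enolate–phenoxide dianion until the cold quench. The step needs enolisation of the lactone CH2 in preference to the hindered methine of the di-ortho-substituted aryl ketone (secured by kinetic acidity and by the benzyl ethers, which remove all OH acids), ring fragmentation in preference to beta-lactone formation or plain retro-aldol (secured by the strain of the four-membered ring) and C- over O-acylation. The last is secured thermodynamically, because an enol lactone from O-acylation is an active ester that the phenoxide reopens, whereas only the C-acylated product leaves the equilibria as a doubly stabilised enolate.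

**Step 5**
Reactants: 11 2-{(1S)-1-[2,4-bis(benzyloxy)-6-hydroxy-5-methyl-3-(2-methylpropanoyl)phenyl]-2-methylpropyl}-3-hydroxy-4,4,6,6-tetramethylcyclohex-2-ene-1,5-dione
Product: 12 2-{(1S)-2-methyl-1-[2,4,6-trihydroxy-3-methyl-5-(2-methylpropanoyl)phenyl]propyl}-3-hydroxy-4,4,6,6-tetramethylcyclohex-2-ene-1,5-dione (target)
Conditions: H2 (1 atm), Pd/C (10 wt % Pd), EtOAc, rt
Reagents that add atoms: none
Why: Catalytic hydrogenolysis of aryl benzyl ethers under neutral conditions at room temperature, which should spare the vinylogous-acid-like aryl ketone and the enolised trione and avoids the acid, base or heat that could start retro-Michael racemisation or dehydrative pyran closure.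

**Compound list**
1 | 2-methylbenzene-1,3,5-triol (2-methylphloroglucinol) | Cc1c(O)cc(O)cc1O | starting material
2 | isobutyryl chloride | CC(C)C(=O)Cl | starting material
3 | 1-(2,4,6-trihydroxy-3-methylphenyl)-2-methylpropan-1-one | Cc1c(O)cc(O)c(C(=O)C(C)C)c1O | intermediate
4 | (E)-4-methylpent-2-enal | CC(C)/C=C/C=O | starting material
5 | (4S)-5,7-dihydroxy-8-methyl-6-(2-methylpropanoyl)-4-(propan-2-yl)chroman-2-one | CC(C)[C@@H]1CC(=O)Oc2c(C)c(O)c(C(=O)C(C)C)c(O)c21 | intermediate
6 | benzyl bromide | BrCc1ccccc1 | starting material
7 | (4S)-5,7-bis(benzyloxy)-8-methyl-6-(2-methylpropanoyl)-4-(propan-2-yl)chroman-2-one | CC(C)[C@@H]1CC(=O)Oc2c(C)c(OCc3ccccc3)c(C(=O)C(C)C)c(OCc3ccccc3)c21 | intermediate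
8 | 2,2,4,4-tetramethylcyclobutane-1,3-dione | CC1(C)C(=O)C(C)(C)C1=O | starting material
9 | (3S,4R)-5,7-bis(benzyloxy)-3-(1-hydroxy-2,2,4,4-tetramethyl-3-oxocyclobutyl)-8-methyl-6-(2-methylpropanoyl)-4-(propan-2-yl)chroman-2-one, 3,4-trans, same spatial arrangement at C4 as in 7, present as its lithium alkoxide | CC(C)[C@@H]1[C@@H](C2(O)C(C)(C)C(=O)C2(C)C)C(=O)Oc2c(C)c(OCc3ccccc3)c(C(=O)C(C)C)c(OCc3ccccc3)c21 | intermediate
10 | (4R)-5,7-bis(benzyloxy)-8-methyl-6-(2-methylpropanoyl)-4-(propan-2-yl)-3-(2,2,4-trimethyl-3-oxopentanoyl)chroman-2-one, C3 configurationally labile, present as its lithium enolates | CC(C)[C@@H]1C(C(=O)C(C)(C)C(=O)C(C)C)C(=O)Oc2c(C)c(OCc3ccccc3)c(C(=O)C(C)C)c(OCc3ccccc3)c21 | intermediate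
11 | 2-{(1S)-1-[2,4-bis(benzyloxy)-6-hydroxy-5-methyl-3-(2-methylpropanoyl)phenyl]-2-methylpropyl}-3-hydroxy-4,4,6,6-tetramethylcyclohex-2-ene-1,5-dione | Cc1c(OCc2ccccc2)c(C(=O)C(C)C)c(OCc2ccccc2)c([C@@H](C2=C(O)C(C)(C)C(=O)C(C)(C)C2=O)C(C)C)c1O | intermediate
12 | 2-{(1S)-2-methyl-1-[2,4,6-trihydroxy-3-methyl-5-(2-methylpropanoyl)phenyl]propyl}-3-hydroxy-4,4,6,6-tetramethylcyclohex-2-ene-1,5-dione | Cc1c(O)c(C(=O)C(C)C)c(O)c([C@@H](C2=C(O)C(C)(C)C(=O)C(C)(C)C2=O)C(C)C)c1O | target

**Step count**
Total step count: 5. Longest linear sequence: 5 steps (1, 3, 5, 7, 11, 12).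

**Steps most likely to fail**

Step 4. The hindered enolate may fail to add to the flanked carbonyl group. The aldolate may be diverted into four-membered lactone closure. The cascade may also stall once proton transfer has produced the stabilised enolate of the keto lactone.

The fallback uses only known chemistry, sets out from 3 and comes back at 12. 2,4,6-Trihydroxyacetophenone is exhaustively C-methylated (MeI, NaOMe, MeOH) to acetylsyncarpic acid F1, which hot aqueous HCl deacetylates to syncarpic acid F2. Knoevenagel condensation with isobutyraldehyde (piperidine cat., CH2Cl2) gives isobutylidenesyncarpic acid F3. Michael addition of the sodium phenoxide of 3 (NaH, THF, rt) through its free ring carbon gives the racemic target F4. Compound 12 is then obtained by preparative chromatography on a chiral stationary phase.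

Step 2. Facial selectivity may be poor with the beta-branched enal, or O-acylation of the phenols may outrun C–C bond formation.

The fallback sets out from 3 and comes back at 7. It moves the stereochemical event from C–C bond formation to hydride delivery onto a planar ring. Pechmann condensation of 3 with ethyl 4-methyl-3-oxopentanoate (MeSO3H, rt) gives 5,7-dihydroxy-8-methyl-6-(2-methylpropanoyl)-4-(propan-2-yl)coumarin F5. Benzylation with 6 (K2CO3, DMF) on the base-robust coumarin gives the dibenzyl coumarin F6. Copper hydride-catalysed asymmetric conjugate reduction then gives 7 (Cu(OAc)2, DTBM-SEGPHOS in the antipode that leads to the (S) product, pinacolborane, toluene, rt).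

Step 3. The lactone may open under carbonate with alkylation of the released phenol and acid. Alkylation of the hindered, hydrogen-bonded OH next to C4 may stay incomplete. Dearomatising C-benzylation may compete.

The fallback sets out from 5 and comes back at 12. It replaces alkylation under base and hydrogenolysis by silylation and fluoride cleavage. TBSOTf and 2,6-lutidine (CH2Cl2, 0 °C) give the bis-silyl lactone F7. The cascade of step 4 with 8 gives the bis-silyl ether F8. Et3N·3HF (THF, rt) then gives 12.

**Further compounds**
F1 | step 4 | 2-acetyl-3-hydroxy-4,4,6,6-tetramethylcyclohex-2-ene-1,5-dione (acetylsyncarpic acid) | CC(=O)C1=C(O)C(C)(C)C(=O)C(C)(C)C1=O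
F2 | step 4 | 5-hydroxy-2,2,6,6-tetramethylcyclohex-4-ene-1,3-dione (syncarpic acid) | CC1(C)C(=O)C=C(O)C(C)(C)C1=O
F3 | step 4 | 2,2,4,4-tetramethyl-6-(2-methylpropylidene)cyclohexane-1,3,5-trione (isobutylidenesyncarpic acid) | CC(C)C=C1C(=O)C(C)(C)C(=O)C(C)(C)C1=O
F4 | step 4 | racemic target | Cc1c(O)c(C(=O)C(C)C)c(O)c(C(C2=C(O)C(C)(C)C(=O)C(C)(C)C2=O)C(C)C)c1O
F5 | step 2 | 5,7-dihydroxy-8-methyl-6-(2-methylpropanoyl)-4-(propan-2-yl)coumarin | CC(C)C1=CC(=O)Oc2c(C)c(O)c(C(=O)C(C)C)c(O)c21
F6 | step 2 | 5,7-bis(benzyloxy)-8-methyl-6-(2-methylpropanoyl)-4-(propan-2-yl)coumarin | CC(C)C1=CC(=O)Oc2c(C)c(OCc3ccccc3)c(C(=O)C(C)C)c(OCc3ccccc3)c21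
F7 | step 3 | (4S)-5,7-bis(tert-butyldimethylsilyloxy)-8-methyl-6-(2-methylpropanoyl)-4-(propan-2-yl)chroman-2-one | CC(C)[C@@H]1CC(=O)Oc2c(C)c(O[Si](C)(C)C(C)(C)C)c(C(=O)C(C)C)c(O[Si](C)(C)C(C)(C)C)c21
F8 | step 3 | bis(tert-butyldimethylsilyl) ether of 12 at the two oxygens flanking the ketone, (S) | Cc1c(O[Si](C)(C)C(C)(C)C)c(C(=O)C(C)C)c(O[Si](C)(C)C(C)(C)C)c([C@@H](C2=C(O)C(C)(C)C(=O)C(C)(C)C2=O)C(C)C)c1O
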